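A direct plan would keep the aromatic ring from the start: 3,5-dimethoxyphenol A1 would be brominated beside the hydroxyl to give 2-bromo-3,5-dimethoxyphenol A2, which would be O-silylated and taken by Br–Li exchange, retro-Brook shift and triflation to the ortho-silyl aryl triflate A3.
Fluoride would then release 3,5-dimethoxybenzyne A4 in the presence of 11-phenylundecanoic acid (compound 1 below), whose carboxyl C–O bond would insert to give hydroxy ketone A5; BBr3 would finally remove both methyl groups.
Weakest would be the run-up of bromination, silylation and triflation: three operations, one giving regioisomeric bromides and one at −100 °C, that only install Br, SiMe3 and OTf, none of which reaches the target.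
Next would be the aryne insertion, the convergent step that consumes both precious partners: protonation of the aryl anion by the acid (plain O-arylation) would compete with the strained four-ring acyl shift, and the site of addition would rest on aryne distortion alone.
Last would be the closing double O-demethylation on the final intermediate, where two ethers must fall, the unchelated para one is slow, and partly methylated mixtures would be likely.
No stereocentre or ring closure would be at stake; the cost would lie in step economy and chemoselectivity.

**Plan of the new route**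
In ring A (the trihydroxyphenyl ring) the ketone carbon, C2, C4 and C6 carry oxygen while C1, C3 and C5 do not: this is the pattern of a linear tetraketide, so ring A can be folded from a chain instead of being substituted.
The retrosynthesis cuts ring bond C1–C2 (acyl-bearing carbon to hydroxyl-bearing carbon) as a Claisen bond, giving methyl 3,5,7-trioxo-17-phenylheptadecanoate, stored with its carbonyl groups masked as a 4-hydroxy-2-pyranone.
It then cuts the bond between the side-chain ketone carbon and the pyranone 6-CH2, giving triacetic acid lactone and the Weinreb amide of 11-phenylundecanoic acid.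
Ring order: the terminal phenyl ring is bought, a pyranone is the only other ring until the end, and ring A arises last.
No Br, SiMe3 or OTf is put on and taken off, no aryne has to add on the right side or outrun a proton, and no oxygen is ever methylated, so nothing has to be demethylated.

Key step: step 3

Remark (assumption): 11-phenylundecanoic acid and 4-hydroxy-6-methyl-2H-pyran-2-one (triacetic acid lactone) are taken as commercial. C1–C8 in the discussion of compound 8 count its chain from the ester carbon.

Step 1
Reactants: 1 11-phenylundecanoic acid
Product: 3 N-methoxy-N-methyl-11-phenylundecanamide, via 1-(1H-imidazol-1-yl)-11-phenylundecan-1-one 2 (not isolated)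
Conditions: CDI (1.2 equiv), CH2Cl2, rt; then MeNHOMe·HCl (1.5 equiv), rt; dilute aq. HCl wash
Reagents that add atoms: N,O-dimethylhydroxylamine hydrochloride, CNOC.Cl; 1,1'-carbonyldiimidazole, O=C(n1ccnc1)n1ccnc1 (its imidazolyl group is carried only by 2; no atom of it stays in 3)
Why: Carboxyl activation by CDI gives acylimidazole 2, which is aminolysed by N,O-dimethylhydroxylamine set free from its hydrochloride by the released imidazole (Weinreb amide formation); the saturated chain and the phenyl ring are inert and no stereocentre is involved.

Step 2
Reactants: 4 4-hydroxy-6-methyl-2H-pyran-2-one; 3 N-methoxy-N-methyl-11-phenylundecanamide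
Product: 7 4-hydroxy-6-(2-oxo-12-phenyldodecyl)-2H-pyran-2-one, via lithium 6-(lithiomethyl)-2-oxo-2H-pyran-4-olate 5 (not isolated), via dilithium 6-[2-(N-methoxy-N-methylamino)-2-oxido-12-phenyldodecyl]-2-oxo-2H-pyran-4-olate 6 (not isolated)
Conditions: 4 (2.0 equiv), LiN(i-Pr)2 (4.1 equiv, commercial solution), THF, −78 °C; then 3 (1.0 equiv), −78 to 0 °C; 1 M HCl
Reagents that add atoms: lithium diisopropylamide, [Li+].CC(C)[N-]C(C)C (its lithium is carried only by 5 and 6; no atom of it stays in 7)
Why: LiN(i-Pr)2 removes first the acidic 4-OH proton and then a proton of the 6-methyl group to give dianion 5, whose carbanion, the last-formed and most nucleophilic site, adds to the Weinreb amide to give the chelated adduct 6 that survives until the acid quench, so that the β-keto pyranone is never exposed to base or to a second addition (Claisen-type C-acylation of a vinylogous enolate dianion with a Weinreb amide; the carbinolamine stereocentre of 6 is racemic and is lost on collapse to the ketone).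

Step 3
Reactants: 7 4-hydroxy-6-(2-oxo-12-phenyldodecyl)-2H-pyran-2-one
Product: 9 11-phenyl-1-(2,4,6-trihydroxyphenyl)undecan-1-one, via methyl 3,5,7-trioxo-17-phenylheptadecanoate 8 (not isolated)
Conditions: Mg(OMe)2 (8 equiv, commercial solution), MeOH, reflux, Ar; then 1 M HCl, 0 °C
Reagents that add atoms: magnesium methoxide, CO[Mg]OC (its methoxy group is carried only by 8; no atom of it stays in 9)
Why: Methoxide opens the lactone carbonyl of 7 to the magnesium polyenolate of triketo ester 8, whose carbon C6, the methylene between the C5 and C7 ketones, attacks the ester carbonyl C1 and expels methoxide, and the 2-acylcyclohexane-1,3,5-trione so formed, the keto tautomer of 9, enolises at once to the benzene ring. The closest known reaction type is the Mg(OMe)2-induced Claisen cyclisation of 6-(2-oxoalkyl)-4-hydroxy-2-pyranones and of 3,5,7-trioxo esters to acylphloroglucinols, the laboratory counterpart of the ring closure carried out by polyketide synthases of the chalcone synthase family. Ring A closes by a 6-exo-trig, Dieckmann-type attack of C6 on C1, so that C6 becomes the acyl-bearing ring carbon C1 of 9 and the ester carbon becomes C2. No stereocentre is formed. The step needs Claisen folding (C6 to C1) and not aldol folding (C2 to the C7 ketone, or chain carbon C8 to C3): in the chelated polyenolate every ketone carbonyl is masked as an enolate, the ester carbonyl is the only electrophile left and is activated by the divalent magnesium ion held between the C1 and C3 oxygens, C6 is the only doubly activated carbon that can reach it through a six-membered ring, and dry methanol keeps C1 an ester and not an inert carboxylate. The net change is an isomerisation of 7, driven by aromatisation.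

**Compound list**
1 | 11-phenylundecanoic acid | OC(=O)CCCCCCCCCCc1ccccc1 | starting material
2 | 1-(1H-imidazol-1-yl)-11-phenylundecan-1-one | O=C(CCCCCCCCCCc1ccccc1)n1ccnc1 | intermediate
3 | N-methoxy-N-methyl-11-phenylundecanamide | CON(C)C(=O)CCCCCCCCCCc1ccccc1 | intermediate
4 | 4-hydroxy-6-methyl-2H-pyran-2-one | CC1=CC(O)=CC(=O)O1 | starting material
5 | lithium 6-(lithiomethyl)-2-oxo-2H-pyran-4-olate | [Li+].[Li+].[CH2-]C1=CC([O-])=CC(=O)O1 | intermediate
6 | dilithium 6-[2-(N-methoxy-N-methylamino)-2-oxido-12-phenyldodecyl]-2-oxo-2H-pyran-4-olate (racemic) | [Li+].[Li+].CON(C)C([O-])(CCCCCCCCCCc1ccccc1)CC1=CC([O-])=CC(=O)O1 | intermediate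
7 | 4-hydroxy-6-(2-oxo-12-phenyldodecyl)-2H-pyran-2-one | O=C(CCCCCCCCCCc1ccccc1)CC1=CC(O)=CC(=O)O1 | intermediate
8 | methyl 3,5,7-trioxo-17-phenylheptadecanoate (present as its magnesium enolate) | COC(=O)CC(=O)CC(=O)CC(=O)CCCCCCCCCCc1ccccc1 | intermediate
9 | 11-phenyl-1-(2,4,6-trihydroxyphenyl)undecan-1-one | O=C(CCCCCCCCCCc1ccccc1)c1c(O)cc(O)cc1O | target

Total step count: 3. Longest linear sequence: 3 steps (1 to 3 to 7 to 9).

**Steps most likely to fail**

1. Step 3 (key step). What may go wrong: folding in the aldol sense instead of the Claisen sense, slow opening of the pyranolate, or retro-Claisen cleavage of the chain by methoxide. The fallback sets out from 7 and comes back at 9. The C4 hydroxyl of 7 would be methylated (Me2SO4, K2CO3, acetone) to 4-methoxy-6-(2-oxo-12-phenyldodecyl)-2H-pyran-2-one F1, a neutral and more electrophilic pyranone. NaOMe in refluxing MeOH would open it to methyl (2E)-3-methoxy-5,7-dioxo-17-phenylheptadec-2-enoate F2, which would not be isolated. In F2 carbon C2 is the vinylic CH of a methyl enol ether and can no longer act as an aldol donor, so the Claisen closure is the one that is left, and it would give 1-(2,6-dihydroxy-4-methoxyphenyl)-11-phenylundecan-1-one F3. The one para methyl ether would then be cleaved with BBr3 in CH2Cl2 to give 9, which is the price of this detour.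

2. Step 2. What may go wrong: sluggish C-acylation because the dilithium salt 5 is poorly soluble and aggregated, and base-induced fragmentation of the N-methoxy amide. The fallback sets out from 3 and comes back at 7. Amide 3 would be reduced with LiAlH4 in THF at −78 °C to 11-phenylundecanal F4, the reduction of a Weinreb amide stopping at the aldehyde. The far more electrophilic aldehyde would be added to dianion 5 in an aldol addition to give racemic 4-hydroxy-6-(2-hydroxy-12-phenyldodecyl)-2H-pyran-2-one F5. The secondary alcohol would then be oxidised (Jones oxidation: CrO3, aq. H2SO4, acetone, 0 °C) to ketone 7, which removes the stereocentre again.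

3. Step 1. What may go wrong: incomplete aminolysis of acylimidazole 2 by the weakly nucleophilic N,O-dimethylhydroxylamine, leaving anhydride or unchanged acid after work-up. The fallback sets out from 1 and comes back at 3. Fischer esterification of 1 (MeOH, cat. H2SO4, reflux) would give methyl 11-phenylundecanoate F6. The ester would then be attacked by the magnesium amide made from MeNHOMe·HCl and i-PrMgCl (THF, −20 °C), which activates the nucleophile and needs no activated carboxyl derivative.

**Further compounds**
F1 | step 3 | 4-methoxy-6-(2-oxo-12-phenyldodecyl)-2H-pyran-2-one | COC1=CC(=O)OC(CC(=O)CCCCCCCCCCc2ccccc2)=C1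
F2 | step 3 | methyl (2E)-3-methoxy-5,7-dioxo-17-phenylheptadec-2-enoate | COC(=O)/C=C(/OC)CC(=O)CC(=O)CCCCCCCCCCc1ccccc1
F3 | step 3 | 1-(2,6-dihydroxy-4-methoxyphenyl)-11-phenylundecan-1-one | COc1cc(O)c(C(=O)CCCCCCCCCCc2ccccc2)c(O)c1
F4 | step 2 | 11-phenylundecanal | O=CCCCCCCCCCCc1ccccc1
F5 | step 2 | 4-hydroxy-6-(2-hydroxy-12-phenyldodecyl)-2H-pyran-2-one (racemic) | OC(CCCCCCCCCCc1ccccc1)CC1=CC(O)=CC(=O)O1
F6 | step 1 | methyl 11-phenylundecanoate | COC(=O)CCCCCCCCCCc1ccccc1
A1 | direct plan | 3,5-dimethoxyphenol | COc1cc(O)cc(OC)c1
A2 | direct plan | 2-bromo-3,5-dimethoxyphenol | COc1cc(O)c(Br)c(OC)c1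
A3 | direct plan | 3,5-dimethoxy-2-(trimethylsilyl)phenyl trifluoromethanesulfonate | COc1cc(OC)c([Si](C)(C)C)c(OS(=O)(=O)C(F)(F)F)c1
A4 | direct plan | 3,5-dimethoxybenzyne | COC1=CC(OC)=CC#C1
A5 | direct plan | 1-(2-hydroxy-4,6-dimethoxyphenyl)-11-phenylundecan-1-one | COc1cc(O)c(C(=O)CCCCCCCCCCc2ccccc2)c(OC)c1
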